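**The choice.** The target is what I want more of, and the next run must be charged with one of these amounts of coupling partner.

| setting | Monday's | Saturday's | Thursday's |
|---|---|---|---|
| starting material | 0.50 M | 0.50 M | 0.50 M |
| coupling partner | 0.300 equiv | 0.600 equiv | 1.20 equiv |
| free catalyst | 3.9 mol% | 3.9 mol% | 3.9 mol% |
| time | 2.5 d | 2.5 d | 2.5 d |

    starting material + free catalyst ⇌ free catalyst + open intermediate (K1 = 2.3, k1 = 3.9 × 10⁻⁴ /M/s)
    free catalyst + open intermediate ⇌ catalyst intermediate (K2 = 6.8 /M, k2 = 0.0012 /M/s)
    coupling partner + catalyst intermediate → free catalyst + target (k3 = 0.0011 /M/s)
    coupling partner + free catalyst + target → free catalyst + over-reaction product (k4 = 0.0023 /M²/s)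

1. amount of target at the end, in percent of the starting material charged for Monday's, Saturday's, Thursday's, in this order
2. how that number moves from the first to the last of them (hardly changes / falls, then rises / falls all the way / rises, then falls / rises all the way)

- "hardly changes" means that all values lie within two and a half points (for a concentration: within two and a half percent of the largest)
- run time (Monday's): 2.5 d

**Break-even.** I call the step from coupling partner and catalyst intermediate to target the making step, and the step from coupling partner, free catalyst and target to over-reaction product the loss step. Both rates carry c(coupling partner), so it cancels when I compare them. The target gains net while c(target) lies below the making constant over the loss constant, times c(catalyst intermediate)/c(free catalyst). That quotient of constants, 0.478 M, is my break-even constant; times the catalyst ratio it gives the break-even concentration, and the ratio of the two rates is a selectivity factor.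

**My reckoning.** Each target costs one coupling partner, so the partner's charge is one ceiling on c(target): 0.150 M on Monday's, 0.300 M on Saturday's and 0.600 M on Thursday's. The break-even is the other ceiling, the point where the gain stops. For a rough value I put c(open intermediate) at the equilibrium of the first step, 0.348 M, and I hold the partner as charged. I let the catalyst intermediate stand where it is made as fast as it goes back and on to target. Then c(catalyst intermediate)/c(free catalyst) is the forward constant of the second step times c(open intermediate), over its back constant plus the making constant times c(coupling partner). The break-even comes to 0.586 M on Monday's, 0.395 M on Saturday's and 0.239 M on Thursday's, so it sinks with the charge. The ceilings cross between the last two: on Saturday's the charge is lower than the break-even, and on Thursday's the break-even is lower than the charge. These are rough ceilings, not yields, but the lower one gives a row that rises, then falls, and I would charge Saturday's.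

**The forecast.** It gives 18%, 26% and 21%, a row that rises, then falls, on the ground that “the best yield should sit near the middle charge”.

**The flask.** The simulation gives 18.6%, 24.2% and 19.6% of target, so the row rises, then falls, turning at 0.67 equiv. At 2.50 d Saturday's holds catalyst intermediate 38.9% against free catalyst 61.1%, which puts its break-even at 0.304 M; its c(target) of 0.121 M lies below that, with the making step ahead of the loss step by a factor of 2.52. At the same time Thursday's holds 21.2% against 78.8%, a break-even of 0.129 M against c(target) of 0.0978 M, and there the making step leads by a factor of 1.32.

The constants used here are assumed, and the outcome is calculated.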